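Feature: in the pyran ring (O, C4, C5, C6, C7, C8) the C3 carbon on C4 and the C9 methyl on C8 lie on the same face. A C3=C9 two-carbon bridge therefore turns the pyran into an 8-oxabicyclo[3.2.1]oct-6-ene with bridgeheads C4 and C8, which is a furan cycloadduct.
Late disconnections: the C7–O ester (E-4-oxooct-2-enoic acid), then the lactone ring at C2–C3. The lactone closes by a Reformatsky reaction of an O5 2-bromopropanoate onto the C3 aldehyde; C2 and C3 are then fixed by oxidation to the enol lactone and syn hydrogenation.
The C6 methyl comes from the C6 ketone (methylenation, hydroxyl-directed hydrogenation). The C3 aldehyde and the C9 methyl come from ozonolysis of the C3=C9 bridge. O5 and O7 come from two exo Rubottom oxidations of the bicyclic ketone.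
The bicyclic ketone comes from the [4+3] cycloaddition of 2-methylfuran with a 1-phenylethoxy-substituted siloxyallyl cation (forms C4–C5 and C7–C8); SmI2 then cuts out the auxiliary ether.
Ring order: the oxygen-bridged seven-membered ring (which holds the pyran) first, then the carbocycle is opened at C3=C9, and the lactone ring is made last.
Key step: step 3

Numbering: target numbering is used for every compound. C1 is the lactone carbonyl, C2 carries CH3, C3 carries OH, C4 carries CH3 and the pyran O, C5 carries the lactone O5, C6 carries CH3, C7 carries O7, C8 carries the pyran O, and C9 is the methyl on C8. The "upper face" is the face of O5, O7 and the C4 methyl.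
Remark on the chemistry (assumption): the orientation of 2-methylfuran and the facial sense of the (R)-auxiliary in step 3 are taken as stated there. If one of the two is reversed, (S)-1-phenylethanol replaces 2, because the adduct then obtained gives the same ketone 8 in step 4.

Step 1
Reactants: 1 1,1-dimethoxypropan-2-one; 2 (R)-1-phenylethanol
Product: 3 1-methoxy-1-[(R)-1-phenylethoxy]propan-2-one (both acetal epimers)
Conditions: TsOH·H2O (cat.), cyclohexane, 40 °C, MeOH removed under reduced pressure, 1 in excess
Reagents that add atoms: none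
Why: Acid-catalysed transacetalisation driven by removal of methanol exchanges a single methoxy group when 1 is in excess, and the benzylic C–O bond of 2 is not broken, so its configuration is kept.

Step 2
Reactants: 3 1-methoxy-1-[(R)-1-phenylethoxy]propan-2-one
Product: 4 3-methoxy-3-[(R)-1-phenylethoxy]-2-(triethylsilyloxy)prop-1-ene (both acetal epimers)
Conditions: LiN(iPr)2, Et3SiCl (in situ quench), THF, −78 °C
Reagents that add atoms: chlorotriethylsilane, CC[Si](Cl)(CC)CC
Why: Kinetic enolisation takes a proton from the open methyl group rather than the hindered acetal C–H, and O-silylation of the enolate gives the terminal silyl enol ether.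

Step 3
Reactants: 4 3-methoxy-3-[(R)-1-phenylethoxy]-2-(triethylsilyloxy)prop-1-ene; 5 2-methylfuran
Product: 7 (1S,4R,5S)-1-methyl-4-[(R)-1-phenylethoxy]-8-oxabicyclo[3.2.1]oct-6-en-3-one, via siloxyallyl cation 6 (not isolated)
Conditions: 5 (1.5 equiv), Me3SiOTf (0.1 equiv), CH2Cl2, −95 °C
Reagents that add atoms: none
Why: Me3SiOTf removes the small methoxy group of 4 and leaves the W-shaped cation 6, which the furan diene captures at its two α-carbons in a compact [4+3] cycloaddition (4π furan plus 2π allyl cation, either asynchronous and concerted or a rapid two-stage closure); loss of the silyl group from the adduct frees the C6 ketone and returns silyl triflate to the chain. The closest known reaction type is the low-temperature [4+3] cycloaddition of furans with alkoxy-substituted siloxyallyl cations generated from silyl enol ethers of α-keto acetals, 1-phenylethyl acetals included. The single event closes the seven-membered carbocycle C3–C4–C5–C6–C7–C8–C9 by intermolecular cycloaddition and with it the pyran ring (O, C4 to C8), in which the former furan oxygen is the bridge. C7 is set by the auxiliary, which directs the furan to the Re face of C7; C8 and C4 follow from the compact approach to the W cation, which puts the ether equatorial (endo) and fixes both bridgeheads relative to C7. The step also needs regioselectivity, which should come from the polarity of the partners: the oxocarbenium carbon C7 is the more electrophilic terminus and pairs with the free, most nucleophilic position 5 of 2-methylfuran, after which the enol silane terminus (C5 of the target) closes on the methyl-stabilised cationic carbon and makes quaternary C4. At −95 °C ring closure should outrun proton loss to a substituted furan, and the minor diastereomer and regioisomer are removed by chromatography.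

Step 4
Reactants: 7 (1S,4R,5S)-1-methyl-4-[(R)-1-phenylethoxy]-8-oxabicyclo[3.2.1]oct-6-en-3-one
Product: 8 (1S,5R)-1-methyl-8-oxabicyclo[3.2.1]oct-6-en-3-one
Conditions: SmI2 (2.5 equiv), THF/MeOH, −78 to 0 °C
Reagents that add atoms: none
Why: This is the SmI2 reductive cleavage of an α-oxygenated ketone, in which the ketyl takes a second electron and expels 1-phenylethoxide once the three-carbon bridge flexes into the boat form that aligns the C7–O bond with the carbonyl π system, methanol protonates the trivalent samarium enolate, and the bridge C–O bonds, which lie near the enolate plane, stay intact.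

Step 5
Reactants: 8 (1S,5R)-1-methyl-8-oxabicyclo[3.2.1]oct-6-en-3-one
Product: 9 5-methyl-3-(triethylsilyloxy)-8-oxabicyclo[3.2.1]octa-2,6-diene (C6=C7 enol ether)
Conditions: LiN(iPr)2, Et3SiCl (in situ quench), THF, −78 °C
Reagents that add atoms: chlorotriethylsilane, CC[Si](Cl)(CC)CC
Why: Silyl enol ether formation removes an exo (axial) α-proton, preferentially at C7 remote from the bridgehead methyl, and the regioisomeric enol ether needs no separation because steps 6 to 8 carry it to the same compound 12.

Step 6
Reactants: 9 5-methyl-3-(triethylsilyloxy)-8-oxabicyclo[3.2.1]octa-2,6-diene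
Product: 10 1-methyl-4-exo-(triethylsilyloxy)-8-oxabicyclo[3.2.1]oct-6-en-3-one
Conditions: mCPBA (1.05 equiv), CH2Cl2, −20 to 0 °C
Reagents that add atoms: 3-chloroperoxybenzoic acid, O=C(OO)c1cccc(Cl)c1
Why: In this Rubottom oxidation the electron-rich enol ether reacts ahead of the bridge alkene, oxygen arrives only on the exo face because the etheno bridge closes the endo face, and the silyl group shifts to the new oxygen, which sets C7 with O7 axial.

Step 7
Reactants: 10 1-methyl-4-exo-(triethylsilyloxy)-8-oxabicyclo[3.2.1]oct-6-en-3-one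
Product: 11 1-methyl-3,4-exo-bis(triethylsilyloxy)-8-oxabicyclo[3.2.1]octa-2,6-diene (C5=C6 enol ether)
Conditions: LiN(iPr)2, Et3SiCl (in situ quench), THF, −78 °C
Reagents that add atoms: chlorotriethylsilane, CC[Si](Cl)(CC)CC
Why: The remaining C7–H of 10 is equatorial and lies in the carbonyl plane, so kinetic enolisation can take only the axial proton at C5, and silylation traps that enolate without touching C7.

Step 8
Reactants: 11 1-methyl-3,4-exo-bis(triethylsilyloxy)-8-oxabicyclo[3.2.1]octa-2,6-diene
Product: 12 1-methyl-2-exo,4-exo-bis(triethylsilyloxy)-8-oxabicyclo[3.2.1]oct-6-en-3-one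
Conditions: mCPBA (1.05 equiv), CH2Cl2, −20 to 0 °C
Reagents that add atoms: 3-chloroperoxybenzoic acid, O=C(OO)c1cccc(Cl)c1
Why: This second Rubottom oxidation again goes on the exo face, since bonding is most advanced at C5, well away from the C7 silyl ether, while the endo face stays closed by the etheno bridge, and this sets C5.

Step 9
Reactants: 12 1-methyl-2-exo,4-exo-bis(triethylsilyloxy)-8-oxabicyclo[3.2.1]oct-6-en-3-one
Product: 14 2,6-cis-bis(hydroxymethyl)-2-methyl-3,5-bis(triethylsilyloxy)tetrahydropyran-4-one, via keto dialdehyde 13 (not isolated)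
Conditions: O3, CH2Cl2, −78 °C; Me2S, −78 °C to rt; then NaBH(OAc)3, AcOH (cat.), CH2Cl2, rt
Reagents that add atoms: ozone, [O-][O+]=O
Why: Ozonolysis cuts the only C=C bond, NaBH(OAc)3 reduces the two aldehydes but not the hindered ketone between two silyloxy groups, and the freed pyran ring flips so that C3, O5, O7 and C9 become equatorial and the C4 methyl axial.

Step 10
Reactants: 14 2,6-cis-bis(hydroxymethyl)-2-methyl-3,5-bis(triethylsilyloxy)tetrahydropyran-4-one
Product: 15 2-(hydroxymethyl)-6-(iodomethyl)-2-methyl-3,5-bis(triethylsilyloxy)tetrahydropyran-4-one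
Conditions: I2 (1.05 equiv), PPh3, imidazole, THF, 0 °C
Reagents that add atoms: iodine, II
Why: Appel-type iodination ends in an SN2 displacement, which is fast at C9 but practically shut off at the neopentyl C3 next to quaternary C4, so the two primary alcohols are told apart.

Step 11
Reactants: 15 2-(hydroxymethyl)-6-(iodomethyl)-2-methyl-3,5-bis(triethylsilyloxy)tetrahydropyran-4-one
Product: 16 2-(hydroxymethyl)-2,6-dimethyl-3,5-bis(triethylsilyloxy)tetrahydropyran-4-one
Conditions: Bu3SnH, AIBN (cat.), toluene, 80 °C
Reagents that add atoms: none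
Why: Radical chain dehalogenation leaves ketone, silyl ethers and alcohol alone and a β-alkoxyalkyl radical does not fragment, whereas a two-electron reductant such as zinc would open the pyran.

Step 12
Reactants: 16 2-(hydroxymethyl)-2,6-dimethyl-3,5-bis(triethylsilyloxy)tetrahydropyran-4-one
Product: 17 [2,6-dimethyl-4-methylene-3,5-bis(triethylsilyloxy)tetrahydropyran-2-yl]methanol
Conditions: Ph3PCH3Br (3 equiv), KOtBu (2.8 equiv), THF, 0 °C to rt
Reagents that add atoms: methyltriphenylphosphonium bromide, C[P+](c1ccccc1)(c1ccccc1)c1ccccc1.[Br-]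
Why: This is a Wittig methylenation as practised on tetrahydropyran-4-ones, in which both α-oxygen groups already hold the stable equatorial position so that reversible enolisation costs no stereocentre, and any O5-to-O3 silyl shift of the alkoxide only anticipates step 13.

Step 13
Reactants: 17 [2,6-dimethyl-4-methylene-3,5-bis(triethylsilyloxy)tetrahydropyran-2-yl]methanol
Product: 18 2,6-dimethyl-4-methylene-5-(triethylsilyloxy)-2-(triethylsilyloxymethyl)tetrahydropyran-3-ol
Conditions: KOtBu (0.2 equiv), THF, 0 °C
Reagents that add atoms: none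
Why: A base-catalysed O-to-O silyl migration through a six-membered pentacoordinate silicate moves the group from the crowded secondary O5 (between quaternary C4 and the methylene carbon) to the primary O3, and since the O7 silyl ether has no hydroxyl neighbour this tells O5 and O7 apart.

Step 14
Reactants: 18 2,6-dimethyl-4-methylene-5-(triethylsilyloxy)-2-(triethylsilyloxymethyl)tetrahydropyran-3-ol
Product: 19 2,4,6-trimethyl-5-(triethylsilyloxy)-2-(triethylsilyloxymethyl)tetrahydropyran-3-ol (C6 methyl equatorial)
Conditions: [Ir(cod)(PCy3)(py)]PF6 (5 mol %), H2 (1 atm), CH2Cl2, 0 °C to rt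
Reagents that add atoms: none
Why: In this hydroxyl-directed homogeneous hydrogenation iridium binds the allylic O5–H, which sits on the upper side of the alkene plane, and delivers hydrogen to that face, so that H6 ends cis to O5 and the C6 methyl equatorial and trans to O5 and O7.

Step 15
Reactants: 19 2,4,6-trimethyl-5-(triethylsilyloxy)-2-(triethylsilyloxymethyl)tetrahydropyran-3-ol; 20 2-bromopropanoyl bromide (racemic)
Product: 21 O5 2-bromopropanoate of 19 (bromide epimers)
Conditions: pyridine, CH2Cl2, 0 °C to rt
Reagents that add atoms: none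
Why: Acylation with an acid bromide is strong enough for the hindered secondary O5–H, the only free hydroxyl, and the bromide-bearing centre is lost later, so racemic 20 serves.

Step 16
Reactants: 21 O5 2-bromopropanoate of 19
Product: 22 C3 aldehyde (2-formyl-2,4,6-trimethyl-5-(triethylsilyloxy)tetrahydropyran-3-yl 2-bromopropanoate)
Conditions: (COCl)2, DMSO, CH2Cl2, −78 to −40 °C; Et3N, −78 to 0 °C
Reagents that add atoms: none
Why: Swern conditions turn a primary triethylsilyl ether directly into the aldehyde (the ether oxygen attacks the chlorosulfonium salt and chloride takes the silicon), while the hindered secondary silyl ether at O7 and the bromo ester are left.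

Step 17
Reactants: 22 C3 aldehyde
Product: 23 bicyclic β-hydroxy δ-lactone (epimers at C2 and C3)
Conditions: SmI2 (2.1 equiv, added to 22), THF, −78 °C
Reagents that add atoms: none
Why: In this intramolecular Reformatsky reaction the α-bromo ester is reduced far faster than the aldehyde and the trivalent samarium enolate closes the lactone ring by 6-(enolendo)-exo-trig formation of C2–C3; the enolate–aldehyde chelate should place the C3 oxygen axial (epimeric to the target), which does not matter because step 18 erases C2 and C3.

Step 18
Reactants: 23 bicyclic β-hydroxy δ-lactone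
Product: 24 enol lactone (3-hydroxy-2-methyl-2-en-1-one form of the β-keto lactone)
Conditions: Dess–Martin periodinane, CH2Cl2, rt
Reagents that add atoms: none
Why: Dess–Martin oxidation converges all C2/C3 epimers on one β-keto lactone, which rests as its conjugated enol and cannot eliminate or epimerise at quaternary C4.

Step 19
Reactants: 24 enol lactone
Product: 25 (2R,3S)-3-hydroxy-2-methyl lactone with O7 triethylsilyl ether
Conditions: H2 (50 bar), Raney Ni (washed neutral), EtOAc, rt
Reagents that add atoms: none
Why: Syn hydrogenation of a 3-alkyl-4-hydroxy-5,6-dihydropyran-2-one over Raney Ni is the known way to cis 3-alkyl-4-hydroxy δ-lactones, and here the axial C4 methyl shields the upper face, so both hydrogens add from below and leave C3–OH and C2–CH3 on the upper face.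

Step 20
Reactants: 25 (2R,3S)-3-hydroxy-2-methyl lactone with O7 triethylsilyl ether
Product: 26 C3,C7-diol lactone
Conditions: HF·pyridine, pyridine, THF, 0 °C to rt
Reagents that add atoms: none
Why: Fluoride desilylation in a weakly acidic medium frees O7–H without the base that could epimerise C2 or dehydrate the β-hydroxy lactone.

Step 21
Reactants: 27 2-butylfuran
Product: 29 (E)-4-oxooct-2-enal, via (Z)-4-oxooct-2-enal 28 (not isolated)
Conditions: NBS, NaHCO3, acetone/H2O, −15 °C; then pyridine, rt
Reagents that add atoms: water, O
Why: Oxidative ring opening of a 2-alkylfuran with NBS in aqueous acetone gives the cis enedicarbonyl compound, and reversible conjugate addition of pyridine isomerises it to the more stable E alkene.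

Step 22
Reactants: 29 (E)-4-oxooct-2-enal
Product: 30 (E)-4-oxooct-2-enoic acid
Conditions: NaClO2, NaH2PO4, 2-methylbut-2-ene, tBuOH/H2O, 0 °C to rt
Reagents that add atoms: sodium chlorite, [Na+].[O-]Cl=O
Why: Pinnick oxidation converts the enal into the acid without touching the ketone or the alkene geometry, and the alkene scavenger takes up the hypochlorous acid.

Step 23
Reactants: 26 C3,C7-diol lactone; 30 (E)-4-oxooct-2-enoic acid
Product: 31 botcinin I
Conditions: 30 (1.05 equiv), DCC (1.1 equiv), DMAP (0.1 equiv), CH2Cl2, −20 to 0 °C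
Reagents that add atoms: none
Why: Steglich esterification should take the equatorial C7 hydroxyl, flanked by two methine carbons, ahead of the C3 hydroxyl, which is neopentyl-like next to quaternary C4, crowded by the cis C2 methyl and made less nucleophilic by the lactone carbonyl.

Compound list
1 | 1,1-dimethoxypropan-2-one | CC(=O)C(OC)OC | starting material
2 | (R)-1-phenylethanol | C[C@@H](O)c1ccccc1 | starting material
3 | 1-methoxy-1-[(R)-1-phenylethoxy]propan-2-one, both acetal epimers | CC(=O)C(OC)O[C@H](C)c1ccccc1 | intermediate
4 | 3-methoxy-3-[(R)-1-phenylethoxy]-2-(triethylsilyloxy)prop-1-ene, both acetal epimers | C=C(O[Si](CC)(CC)CC)C(OC)O[C@H](C)c1ccccc1 | intermediate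
5 | 2-methylfuran | Cc1ccco1 | starting material
6 | (E)-1-[(R)-1-phenylethoxy]-2-(triethylsilyloxy)allyl cation, triflate (not isolated) | C=C(O[Si](CC)(CC)CC)/C=[O+]/[C@H](C)c1ccccc1.[O-]S(=O)(=O)C(F)(F)F | intermediate
7 | (1S,4R,5S)-1-methyl-4-[(R)-1-phenylethoxy]-8-oxabicyclo[3.2.1]oct-6-en-3-one; ether on C7 equatorial (endo), bridgeheads are C4 (methyl) and C8 | O=C1C[C@@]2(C)C=C[C@@H]([C@H]1O[C@H](C)c1ccccc1)O2 | intermediate
8 | (1S,5R)-1-methyl-8-oxabicyclo[3.2.1]oct-6-en-3-one | O=C1C[C@@]2(C)C=C[C@@H](C1)O2 | intermediate
9 | 5-methyl-3-(triethylsilyloxy)-8-oxabicyclo[3.2.1]octa-2,6-diene; C6=C7 enol ether, bridgeheads as in 8 | CC[Si](CC)(CC)OC1=C[C@@H]2C=C[C@](C)(C1)O2 | intermediate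
10 | 1-methyl-4-exo-(triethylsilyloxy)-8-oxabicyclo[3.2.1]oct-6-en-3-one; O7 axial, syn to the oxygen bridge | O=C1C[C@@]2(C)C=C[C@@H]([C@@H]1O[Si](CC)(CC)CC)O2 | intermediate
11 | 1-methyl-3,4-exo-bis(triethylsilyloxy)-8-oxabicyclo[3.2.1]octa-2,6-diene; C5=C6 enol ether | CC[Si](CC)(CC)OC1=C[C@@]2(C)C=C[C@@H]([C@@H]1O[Si](CC)(CC)CC)O2 | intermediate
12 | 1-methyl-2-exo,4-exo-bis(triethylsilyloxy)-8-oxabicyclo[3.2.1]oct-6-en-3-one; O5 and O7 both axial, syn to the oxygen bridge | O=C1[C@H](O[Si](CC)(CC)CC)[C@@]2(C)C=C[C@@H]([C@@H]1O[Si](CC)(CC)CC)O2 | intermediate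
13 | 2-methyl-4-oxo-3,5-bis(triethylsilyloxy)tetrahydropyran-2,6-dicarbaldehyde; formyl groups cis, each silyloxy trans to its neighbouring formyl (not isolated) | CC[Si](CC)(CC)O[C@@H]1C(=O)[C@H](O[Si](CC)(CC)CC)[C@@](C)(C=O)O[C@H]1C=O | intermediate
14 | 2,6-bis(hydroxymethyl)-2-methyl-3,5-bis(triethylsilyloxy)tetrahydropyran-4-one; C3 and C9 cis and equatorial, O5 and O7 equatorial, C4 methyl axial | CC[Si](CC)(CC)O[C@@H]1C(=O)[C@H](O[Si](CC)(CC)CC)[C@@](C)(CO)O[C@H]1CO | intermediate
15 | 2-(hydroxymethyl)-6-(iodomethyl)-2-methyl-3,5-bis(triethylsilyloxy)tetrahydropyran-4-one; iodide on C9, configuration as in 14 | CC[Si](CC)(CC)O[C@@H]1C(=O)[C@H](O[Si](CC)(CC)CC)[C@@](C)(CO)O[C@H]1CI | intermediate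
16 | 2-(hydroxymethyl)-2,6-dimethyl-3,5-bis(triethylsilyloxy)tetrahydropyran-4-one; configuration as in 14 | CC[Si](CC)(CC)O[C@@H]1C(=O)[C@H](O[Si](CC)(CC)CC)[C@@](C)(CO)O[C@H]1C | intermediate
17 | [2,6-dimethyl-4-methylene-3,5-bis(triethylsilyloxy)tetrahydropyran-2-yl]methanol; configuration as in 14 | CC[Si](CC)(CC)O[C@@H]1C(=C)[C@H](O[Si](CC)(CC)CC)[C@@](C)(CO)O[C@H]1C | intermediate
18 | 2,6-dimethyl-4-methylene-5-(triethylsilyloxy)-2-(triethylsilyloxymethyl)tetrahydropyran-3-ol; O5–H free, O3 and O7 silylated | CC[Si](CC)(CC)O[C@@H]1C(=C)[C@H](O)[C@@](C)(CO[Si](CC)(CC)CC)O[C@H]1C | intermediate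
19 | 2,4,6-trimethyl-5-(triethylsilyloxy)-2-(triethylsilyloxymethyl)tetrahydropyran-3-ol; C6 methyl equatorial, trans to O5 and O7 | CC[Si](CC)(CC)O[C@@H]1[C@@H](C)[C@H](O)[C@@](C)(CO[Si](CC)(CC)CC)O[C@H]1C | intermediate
20 | 2-bromopropanoyl bromide (racemic) | CC(Br)C(=O)Br | starting material
21 | O5 2-bromopropanoate of 19, bromide epimers | CC[Si](CC)(CC)O[C@@H]1[C@@H](C)[C@H](OC(=O)C(C)Br)[C@@](C)(CO[Si](CC)(CC)CC)O[C@H]1C | intermediate
22 | 2-formyl-2,4,6-trimethyl-5-(triethylsilyloxy)tetrahydropyran-3-yl 2-bromopropanoate; C3 aldehyde, bromide epimers | CC[Si](CC)(CC)O[C@@H]1[C@@H](C)[C@H](OC(=O)C(C)Br)[C@@](C)(C=O)O[C@H]1C | intermediate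
23 | trans-fused pyrano-δ-lactone with C3–OH and C2–CH3, epimers at C2 and C3, O7 triethylsilyl ether | CC[Si](CC)(CC)O[C@@H]1[C@@H](C)[C@@H]2OC(=O)C(C)C(O)[C@@]2(C)O[C@H]1C | intermediate
24 | enol form of the C3-oxo lactone (C2=C3 enol), O7 triethylsilyl ether | CC[Si](CC)(CC)O[C@@H]1[C@@H](C)[C@@H]2OC(=O)C(C)=C(O)[C@@]2(C)O[C@H]1C | intermediate
25 | (2R,3S)-hydroxy lactone, C2–CH3 and C3–OH cis on the upper face, O7 triethylsilyl ether | CC[Si](CC)(CC)O[C@@H]1[C@@H](C)[C@@H]2OC(=O)[C@H](C)[C@H](O)[C@@]2(C)O[C@H]1C | intermediate
26 | C3,C7-diol lactone (7-deacyl core of the target) | O[C@@H]1[C@@H](C)[C@@H]2OC(=O)[C@H](C)[C@H](O)[C@@]2(C)O[C@H]1C | intermediate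
27 | 2-butylfuran | CCCCc1ccco1 | starting material
28 | (Z)-4-oxooct-2-enal (not isolated) | CCCCC(=O)/C=C\C=O | intermediate
29 | (E)-4-oxooct-2-enal | CCCCC(=O)/C=C/C=O | intermediate
30 | (E)-4-oxooct-2-enoic acid | CCCCC(=O)/C=C/C(=O)O | intermediate
31 | botcinin I | CCCCC(=O)/C=C/C(=O)O[C@@H]1[C@@H](C)[C@@H]2OC(=O)[C@H](C)[C@H](O)[C@@]2(C)O[C@H]1C | target

Total step count: 23. Longest linear sequence: 21 (steps 1 to 20 and step 23).

Steps most likely to fail

Step 3 (key step).
- What may go wrong: the furan may add in the opposite orientation. The auxiliary may shield the cation face too weakly. The first-formed furanyl cation may lose a proton (aromatic substitution) before the second bond to the methyl-bearing carbon forms.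
- Fallback: it sets out from 5, returns at 8, and takes the absolute configuration from a resolution instead of an auxiliary.
- 2-Methylfuran is combined with 1,1,3-trichloropropan-2-one and NaOCH2CF3 in CF3CH2OH at 0 °C. This is a [4+3] cycloaddition of the symmetric 1,3-dichloro-oxyallyl cation, so no regiochemical question arises. It gives 2,4-dichloro-1-methyl-8-oxabicyclo[3.2.1]oct-6-en-3-one F1.
- Zn/Cu couple with NH4Cl in MeOH removes both chlorides and gives racemic 1-methyl-8-oxabicyclo[3.2.1]oct-6-en-3-one F2.
- Preparative chromatography on a cellulose carbamate chiral phase delivers 8 and sets aside its (1R,5S) antipode F3.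

Step 14.
- What may go wrong: hydrogen may be delivered from the lower, sterically open face. The equatorial hydroxyl lies close to the alkene plane and the axial C4 methyl crowds the upper face. The alkene may also migrate into the ring.
- Fallback: it goes from 18 straight to 19 and makes no new compound (F0). The control element changes from catalyst delivery to product stability.
- Radical hydrogen-atom-transfer hydrogenation (Mn(dpm)3 cat., PhSiH3, tBuOOH, iPrOH, rt) puts a hydrogen atom on the CH2 terminus. The tertiary C6 radical then takes its second hydrogen so as to leave the methyl equatorial, because an axial C6 methyl would be syn-axial to the C4 methyl.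

Step 19.
- What may go wrong: hydrogen uptake at the tetrasubstituted enol double bond next to quaternary C4 may be slow. Reduction may also go through the keto tautomer, which would lose the cis relation between C2 and C3.
- Fallback: it sets out from 19, returns at 26, and builds C1–C3 by chelate-controlled addition instead of ring closure and hydrogenation.
- Et3SiOTf and 2,6-lutidine give the tris(triethylsilyl) ether F4.
- Swern conditions as in step 16 give the O5,O7-bis(triethylsilyl) C3 aldehyde F5.
- CH2=C(CH3)MgBr with MgBr2·OEt2 in CH2Cl2 at −78 °C adds under Cram chelate control. Magnesium is held between the aldehyde oxygen and the pyran oxygen, and attack comes past the C4 methyl rather than past C5. This gives the (3S)-allylic alcohol F6.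
- 9-BBN followed by H2O2/NaOH, which is anti-selective for 1,1-disubstituted allylic alcohols, gives the anti 2-methyl-1,3-diol F7 and sets C2.
- HF·pyridine gives the tetraol F8.
- TEMPO with PhI(OAc)2 oxidises only the primary C1 hydroxyl. The resulting aldehyde forms a lactol with O5–H, and this is oxidised on to the lactone 26.

Further compounds
F1 | step 3 | 2,4-dichloro-1-methyl-8-oxabicyclo[3.2.1]oct-6-en-3-one (racemic, chloride epimers) | O=C1C(Cl)C2(C)C=CC(O2)C1Cl
F2 | step 3 | racemic 1-methyl-8-oxabicyclo[3.2.1]oct-6-en-3-one | O=C1CC2(C)C=CC(C1)O2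
F3 | step 3 | (1R,5S)-1-methyl-8-oxabicyclo[3.2.1]oct-6-en-3-one | O=C1C[C@]2(C)C=C[C@H](C1)O2
F0 | step 14 | none | none
F4 | step 19 | 2,4,6-trimethyl-3,5-bis(triethylsilyloxy)-2-(triethylsilyloxymethyl)tetrahydropyran, configuration as in 19 | CC[Si](CC)(CC)O[C@@H]1[C@@H](C)[C@H](O[Si](CC)(CC)CC)[C@@](C)(CO[Si](CC)(CC)CC)O[C@H]1C
F5 | step 19 | 2,4,6-trimethyl-3,5-bis(triethylsilyloxy)tetrahydropyran-2-carbaldehyde | CC[Si](CC)(CC)O[C@@H]1[C@@H](C)[C@H](O[Si](CC)(CC)CC)[C@@](C)(C=O)O[C@H]1C
F6 | step 19 | (3S)-allylic alcohol from isopropenyl addition to F5 | CC[Si](CC)(CC)O[C@@H]1[C@@H](C)[C@H](O[Si](CC)(CC)CC)[C@@](C)([C@@H](O)C(C)=C)O[C@H]1C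
F7 | step 19 | anti 2-methyl-1,3-diol (C1–OH, C3–OH), O5 and O7 triethylsilyl ethers | CC[Si](CC)(CC)O[C@@H]1[C@@H](C)[C@H](O[Si](CC)(CC)CC)[C@@](C)([C@@H](O)[C@@H](C)CO)O[C@H]1C
F8 | step 19 | tetraol (C1, C3, C5, C7 hydroxyls free) | O[C@@H]1[C@@H](C)[C@H](O)[C@@](C)([C@@H](O)[C@@H](C)CO)O[C@H]1C
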